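The target is cut back to symmetric methylene-bis(filicinic acid) and one seven-carbon thia-diacid: the terminal methyl carbons of the butanoyl chain on C1 (ring A) and of the propanoyl chain on C5' (ring B) are read as two carbons that once shared a sulfur atom. One twofold C-acylation with carbodiimide and DMAP under slow-addition dilution joins both acyl carbons to the only unsubstituted carbon of each ring and closes a 15-membered thia-bridged ring, so the butanoyl/propanoyl pairing is decided intramolecularly. Its precursors are the bis-trione, with one free ring CH per ring, and 4-(2-carboxyethylsulfanyl)butanoic acid; nickel hydrogenolysis of the two C–S bonds then uncovers both methyl groups.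

Key step: step 5

Remark: the β-triketone rings are drawn as one enol tautomer of a rapidly equilibrating set, the target has no stereocentre, ring A is numbered C1 (acyl-bearing) to C6 with the bridge methylene as C7, ring B is primed with C1' on the bridge and C5' acyl-bearing, and 2,4,6-trihydroxyacetophenone is taken as the purchased form of acetylated phloroglucinol.

Step 1
Reactants: 1 2,4,6-trihydroxyacetophenone
Product: 2 2-acetylfilicinic acid (2-acetyl-3,5-dihydroxy-4,4-dimethylcyclohexa-2,5-dien-1-one)
Conditions: MeI (2.2 equiv), NaOMe (3 equiv), MeOH, 0 °C to rt
Reagents that add atoms: iodomethane, CI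
Why: Dearomatising geminal C-methylation of the acylphloroglucinol polyphenoxide, the known entry to acylfilicinic acids; the acetyl group blocks one ring carbon and the MeI stoichiometry limits the reaction to two methyl groups, with under- and over-methylated by-products removed by chromatography.

Step 2
Reactants: 2 2-acetylfilicinic acid
Product: 3 filicinic acid (3,5-dihydroxy-4,4-dimethylcyclohexa-2,5-dien-1-one)
Conditions: 6 M aq. HCl, reflux
Reagents that add atoms: none
Why: Acid-catalysed hydrolytic deacylation (retro-Claisen-type C–C cleavage) of a 2-acyl cyclic 1,3-dione: water adds to the protonated exocyclic acetyl carbonyl and the stabilised filicinic acid enol is expelled together with acetic acid, while the gem-dimethyl ring is inert to hot mineral acid.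

Step 3
Reactants: 3 filicinic acid (2 molecules); 4 formaldehyde
Product: 5 methylene-bis(filicinic acid)
Conditions: 37% aq. CH2O (1 equiv) added slowly to 3 (5 equiv), EtOH/H2O, rt; excess 3 recovered
Reagents that add atoms: none
Why: Knoevenagel condensation of one molecule of 3 with formaldehyde to the 2-methylene trione followed by Michael addition of a second molecule, the reaction type that gives methylene-bis-dimedone; the large excess of 3 and the slow addition of 4 should keep the doubly nucleophilic monomer from growing beyond the dimer.

Step 4
Reactants: 6 3-sulfanylpropanoic acid; 7 ethyl 4-bromobutanoate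
Product: 9 4-(2-carboxyethylsulfanyl)butanoic acid, via thioether ester acid 8 (not isolated)
Conditions: NaOH (2.1 equiv), EtOH/H2O, 0 °C to rt; then NaOH (2 equiv), 50 °C; then aq. HCl
Reagents that add atoms: sodium hydroxide, [Na+].[OH-]
Why: SN2 S-alkylation of the primary bromide by the thiolate, which is far more nucleophilic than carboxylate or hydroxide, followed in the same flask by ester saponification and acidification.

Step 5
Reactants: 5 methylene-bis(filicinic acid); 9 4-(2-carboxyethylsulfanyl)butanoic acid
Product: 12 15-membered thia-bridged bis-triketone macrocycle, via butanoyl-linked seco acid 10 (not isolated), via propanoyl-linked seco acid 11 (not isolated)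
Conditions: 5 (2 mM) and DMAP (6 equiv) in CH2Cl2, rt; 9 (1.0 equiv, in THF) and DCC (2.4 equiv, in CH2Cl2) added simultaneously from two syringes over 12 h; then 40 °C; dilute HCl work-up
Reagents that add atoms: none
Why: Proposed new method: DCC converts each carboxyl of 9 into an O-acylisourea that DMAP relays as an N-acylpyridinium ion; this acylates an enol oxygen of 5, and DMAP then reopens the enol ester to an acylpyridinium/enolate pair that recombines at the one unsubstituted ring carbon (C1 or C5'), where the internally hydrogen-bonded 2-acyl triketone, held as its DMAP salt, is the most stable resting place of the acyl group. The closest known reaction type is the carbodiimide/DMAP C-acylation of cyclic 1,3-diones by O-acylation and O-to-C acyl shift, which has not been used twice on one tethered diacid to close a ring. The first acylation is intermolecular and gives seco acids 10 and 11, which converge because 5 is symmetric; the second is an intramolecular acyl substitution (exo-trig attack of the remaining free enol carbon on the tethered activated acyl carbon) that closes the 15-membered ring C1–(CO)CH2CH2CH2–S–CH2CH2(CO)–C5'–C6'–C1'–C7–C5–C6. No stereocentre is formed, so no stereocontrol element is needed. The step needs C- over O-acylation, secured by the reversibility of O-acylation under excess DMAP and by each ring offering a single acylatable carbon, and ring closure over chain growth, secured by the simultaneous slow addition of 9 and DCC to dilute 5 and by the hydrogen-bonded bis-enol core that places C1 and C5' on the same face of the C7 bridge. Excess DMAP, partly protonated by the acidic trione, also intercepts the O-acylisourea before it can rearrange to an N-acylurea at low concentration.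

Step 6
Reactants: 12 15-membered thia-bridged bis-triketone macrocycle
Product: 13 CNP0260944.0 (the butanoyl/propanoyl methylene-bis(acylfilicinic acid))
Conditions: Raney Ni (W-2, acetone-deactivated, washed neutral, excess), EtOH, rt to 50 °C
Reagents that add atoms: none
Why: Raney Ni hydrogenolysis of both C(sp3)–S bonds of the dialkyl thioether (reductive desulfurisation) turns the two sulfur-bound carbons into the terminal methyl groups of the butanoyl and propanoyl chains; neutral, deactivated nickel should leave the chelated, enolised triketone carbonyls and the C7 bridge untouched and avoids base-induced exchange of the bridge.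

Compound list
1 | 2,4,6-trihydroxyacetophenone | CC(=O)c1c(O)cc(O)cc1O | starting material
2 | 2-acetylfilicinic acid (2-acetyl-3,5-dihydroxy-4,4-dimethylcyclohexa-2,5-dien-1-one) | CC(=O)C1=C(O)C(C)(C)C(O)=CC1=O | intermediate
3 | filicinic acid (3,5-dihydroxy-4,4-dimethylcyclohexa-2,5-dien-1-one) | O=C1C=C(O)C(C)(C)C(O)=C1 | intermediate
4 | formaldehyde | C=O | starting material
5 | methylene-bis(filicinic acid) | O=C1C=C(O)C(C)(C)C(O)=C1CC1=C(O)C(C)(C)C(O)=CC1=O | intermediate
6 | 3-sulfanylpropanoic acid | OC(=O)CCS | starting material
7 | ethyl 4-bromobutanoate | CCOC(=O)CCCBr | starting material
8 | 3-[(4-ethoxy-4-oxobutyl)sulfanyl]propanoic acid (thioether ester acid, present as its sodium salt) | CCOC(=O)CCCSCCC(=O)O | intermediate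
9 | 4-(2-carboxyethylsulfanyl)butanoic acid | OC(=O)CCCSCCC(=O)O | intermediate
10 | butanoyl-linked seco acid (5 acylated at C1 by the butanoic end of 9, free propanoic acid end) | OC(=O)CCSCCCC(=O)C1=C(O)C(C)(C)C(O)=C(CC2=C(O)C(C)(C)C(O)=CC2=O)C1=O | intermediate
11 | propanoyl-linked seco acid (5 acylated at C1 by the propanoic end of 9, free butanoic acid end) | OC(=O)CCCSCCC(=O)C1=C(O)C(C)(C)C(O)=C(CC2=C(O)C(C)(C)C(O)=CC2=O)C1=O | intermediate
12 | 15-membered thia-bridged bis-triketone macrocycle | O=C1CCCSCCC(=O)C2=C(O)C(C)(C)C(O)=C(CC3=C(O)C(C)(C)C(O)=C1C3=O)C2=O | intermediate
13 | CNP0260944.0, 2-butanoyl-6-[(2,6-dihydroxy-3,3-dimethyl-4-oxo-5-propanoylcyclohexa-1,5-dien-1-yl)methyl]-3,5-dihydroxy-4,4-dimethylcyclohexa-2,5-dien-1-one | CCCC(=O)C1=C(O)C(C)(C)C(O)=C(CC2=C(O)C(C)(C)C(O)=C(C(=O)CC)C2=O)C1=O | target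

Total step count: 6 steps. Longest linear sequence: 5 steps (steps 1, 2, 3, 5 and 6); step 4 is a one-step side branch.

Steps most likely to fail

Step 5 (Proposed new method). What may go wrong: chain growth to open 2:1 and oligomeric acylation products in place of ring closure, arrest at the O-acyl enol ester stage, and diversion of the activated acid into an N-acylurea at the low concentration that the ring closure needs. The fallback uses known chemistry and sets out from 5. A Steglich-type C-acylation with butanoic acid (1 equiv), DCC and DMAP in CH2Cl2 should give the mono-butanoyl methylene-bis(filicinic acid) F1, which is separated from unreacted 5 and from doubly acylated material. A second C-acylation of the same type with propanoic acid, DCC and DMAP at the remaining free carbon C5' should then give the target. The fallback comes back to the route at 13, and step 6 is not needed.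

Step 6. What may go wrong: over-reduction of the chelated acyl carbonyl or ring enone units, loss of the acidic polyketone by chelation to nickel, or exchange of the methylene bridge under residual alkali, which would scramble the two acyl-bearing rings. The fallback is a sulfur-free assembly that sets out from 3. C-acylation of 3 with butanoic acid (DCC, DMAP, CH2Cl2) should give 2-butanoylfilicinic acid F2, and the same reaction with propanoic acid should give 2-propanoylfilicinic acid F3. A Mannich reaction of F3 with formaldehyde 4 and dimethylamine should give 6-(dimethylaminomethyl)-2-propanoylfilicinic acid F4. Warming F4 with F2 in a neutral solvent should release dimethylamine and a methylene trione, which the free ring carbon of F2 traps in a Michael addition. The fallback comes back to the route at 13.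

Step 3. What may go wrong: chain growth beyond the dimer, because 3 and the product 5 both still carry nucleophilic ring carbons that can react with further formaldehyde. The fallback sets out from 2, which has only one free ring carbon. Condensation of 2 with formaldehyde 4 in 1% aq. NaOH at rt should give methylene-bis(2-acetylfilicinic acid) F5 without oligomers. Removal of both acetyl groups under the conditions of step 2, at the lowest temperature that still cleaves them, should give the bis-trione. The fallback comes back to the route at 5.

Further compounds
F1 | step 5 | mono-butanoyl methylene-bis(filicinic acid) | CCCC(=O)C1=C(O)C(C)(C)C(O)=C(CC2=C(O)C(C)(C)C(O)=CC2=O)C1=O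
F2 | step 6 | 2-butanoylfilicinic acid | CCCC(=O)C1=C(O)C(C)(C)C(O)=CC1=O
F3 | step 6 | 2-propanoylfilicinic acid | CCC(=O)C1=C(O)C(C)(C)C(O)=CC1=O
F4 | step 6 | 6-(dimethylaminomethyl)-2-propanoylfilicinic acid | CCC(=O)C1=C(O)C(C)(C)C(O)=C(CN(C)C)C1=O
F5 | step 3 | methylene-bis(2-acetylfilicinic acid) | CC(=O)C1=C(O)C(C)(C)C(O)=C(CC2=C(O)C(C)(C)C(O)=C(C(C)=O)C2=O)C1=O
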